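**Retrosynthetic overview** (ring A = benzo ring of the indane, ring B = its five-membered ring, ring C = 2,4-dioxygenated aryl on C3, ring D = 3,5-dioxygenated aryl on C2, ring E = vanillyl ring)
1. Feature used: C1–C2–C3 of ring B is an unbroken three-carbon chain. C3 bears ring C, so a cation at C3 is stabilised like a quinone methide. C1 is joined through C7a to ring A, whose C3a lies ortho to the oxygen on C4 and para to the oxygen on C6.
2. Endgame: seven isopropyl ethers are removed last. The E-benzylidene at C1 comes from a 1-aroylindane by reduction and dehydration, which erases the C1 stereocentre.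
3. Key disconnection: bond C3–C3a is traded for bond C1–C3, which folds ring B back to a 1,2,3-triarylcyclopropyl vanillyl ketone. In the forward sense a Lewis acid heterolyses C1–C3 and ring A recaptures C3 by a Friedel–Crafts reaction.
4. The cyclopropane comes from a Z-stilbene (C2=C3) and an aryl diazoketone (C1) by asymmetric dirhodium carbene transfer, which fixes C2. The stilbene comes from a Perkin condensation and decarboxylation. The diazoketone comes from a Weinreb ketone synthesis and diazo transfer.
5. Ring order: the four benzene rings are bought, the cyclopropane is made first, and ring B is then made at its expense.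

Key step: step 11

Assumption: the sense of induction of Rh2(S-PTAD)4 is carried over from its styrene cyclopropanations, with the alkene carbon that bears ring C playing the part of the styrene benzylic carbon; should the other antipode form, Rh2(R-PTAD)4 is used with no other change.

**Step 1**
Reactants: 1 3,5-dihydroxyphenylacetic acid
Product: 2 isopropyl (3,5-diisopropoxyphenyl)acetate
Conditions: 2-bromopropane (5 equiv), K2CO3, DMF, 70 °C
Reagents that add atoms: 2-bromopropane, CC(C)Br
Why: Williamson ether synthesis combined with carboxylate O-alkylation, in which K2CO3 in DMF deprotonates both phenols and the acid and each oxygen is alkylated by the secondary bromide, so one operation masks all acidic sites and no stereocentre is formed.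

**Step 2**
Reactants: 2 isopropyl (3,5-diisopropoxyphenyl)acetate
Product: 3 (3,5-diisopropoxyphenyl)acetic acid
Conditions: NaOH, THF–MeOH–H2O, 50 °C; then 1 M HCl
Reagents that add atoms: sodium hydroxide, [Na+].[OH-]
Why: Saponification by acyl–oxygen cleavage frees the acid, while the aryl isopropyl ethers offer hydroxide no point of attack.

**Step 3**
Reactants: 3 (3,5-diisopropoxyphenyl)acetic acid
Product: 5 2-(3,5-diisopropoxyphenyl)-N-methoxy-N-methylacetamide, via acyl imidazolide 4 (not isolated)
Conditions: 1,1'-carbonyldiimidazole, CH2Cl2, rt; then MeNHOMe·HCl, rt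
Reagents that add atoms: N,O-dimethylhydroxylamine hydrochloride, CNOC.Cl
Why: Amide coupling through the acyl imidazolide gives the Weinreb amide under neutral activation that avoids ketene formation from the arylacetyl unit.

**Step 4**
Reactants: 6 4-bromo-2-methoxyphenol
Product: 7 4-bromo-1-isopropoxy-2-methoxybenzene
Conditions: 2-bromopropane, K2CO3, DMF, 70 °C
Reagents that add atoms: 2-bromopropane, CC(C)Br
Why: Williamson ether synthesis on the single phenol, the aryl bromide being inert to carbonate.

**Step 5**
Reactants: 7 4-bromo-1-isopropoxy-2-methoxybenzene; 5 2-(3,5-diisopropoxyphenyl)-N-methoxy-N-methylacetamide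
Product: 9 2-(3,5-diisopropoxyphenyl)-1-(4-isopropoxy-3-methoxyphenyl)ethanone, via arylmagnesium bromide 8 (not isolated)
Conditions: 7, Mg turnings, THF, reflux; then 5 (0.7 equiv), THF, 0 °C; then 1 M HCl
Reagents that add atoms: none
Why: Weinreb ketone synthesis, in which the aryl Grignard reagent adds once to give a magnesium-chelated tetrahedral adduct that lasts until the acidic quench, the magnesium reagent being chosen over the aryllithium to limit deprotonation of the benzylic CH2.

**Step 6**
Reactants: 9 2-(3,5-diisopropoxyphenyl)-1-(4-isopropoxy-3-methoxyphenyl)ethanone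
Product: 10 2-diazo-2-(3,5-diisopropoxyphenyl)-1-(4-isopropoxy-3-methoxyphenyl)ethanone
Conditions: 4-acetamidobenzenesulfonyl azide, DBU, MeCN, 0 °C → rt
Reagents that add atoms: 4-acetamidobenzenesulfonyl azide, CC(=O)Nc1ccc(cc1)S(=O)(=O)N=[N+]=[N-]
Why: Regitz diazo transfer, in which DBU enolises the methylene activated by both aryl and aroyl groups and the enolate takes the two terminal nitrogens of the sulfonyl azide with release of the sulfonamide.

**Step 7**
Reactants: 11 2,4-dihydroxybenzaldehyde
Product: 12 2,4-diisopropoxybenzaldehyde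
Conditions: 2-bromopropane (4 equiv), K2CO3, DMF, 80 °C
Reagents that add atoms: 2-bromopropane, CC(C)Br
Why: Williamson ether synthesis, with excess bromide and a higher temperature because the hydrogen-bonded 2-hydroxyl reacts more slowly than the 4-hydroxyl.

**Step 8**
Reactants: 3 (3,5-diisopropoxyphenyl)acetic acid; 12 2,4-diisopropoxybenzaldehyde
Product: 13 (E)-2-(3,5-diisopropoxyphenyl)-3-(2,4-diisopropoxyphenyl)prop-2-enoic acid (the two aryl groups cis)
Conditions: Ac2O, Et3N, 120 °C; then H2O, 80 °C; acid–base extraction
Reagents that add atoms: none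
Why: Perkin condensation of the arylacetic acid (as its mixed anhydride enolate) with the aldehyde, in which elimination from the favoured aldol acetate sets the carboxyl group trans to the β-aryl group, so the two aryl rings end up cis as the later alkene requires.

**Step 9**
Reactants: 13 (E)-2-(3,5-diisopropoxyphenyl)-3-(2,4-diisopropoxyphenyl)prop-2-enoic acid
Product: 14 (Z)-2,3',4,5'-tetraisopropoxystilbene
Conditions: Cu powder, quinoline, 200 °C
Reagents that add atoms: none
Why: Copper-mediated protodecarboxylation of a 2,3-diarylacrylic acid runs through a configurationally stable vinylcopper species that is protonated with retention, which should deliver the Z-stilbene more dependably than a Wittig reaction of a semi-stabilised benzylide.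

**Step 10**
Reactants: 14 (Z)-2,3',4,5'-tetraisopropoxystilbene; 10 2-diazo-2-(3,5-diisopropoxyphenyl)-1-(4-isopropoxy-3-methoxyphenyl)ethanone
Product: 15 [(1S,2S,3R)-1,2-bis(3,5-diisopropoxyphenyl)-3-(2,4-diisopropoxyphenyl)cyclopropyl](4-isopropoxy-3-methoxyphenyl)methanone (three aryl groups on one face, aroyl group on the other)
Conditions: Rh2(S-PTAD)4 (2 mol %), 10 (1.5 equiv) added over 4 h to 14, 2,2-dimethylbutane–CH2Cl2, 40 °C; filtration through Et3N-deactivated silica
Reagents that add atoms: none
Why: Dirhodium-catalysed asymmetric cyclopropanation with a donor/acceptor carbene, in which loss of N2 gives an electrophilic rhodium carbene that bonds first to the alkene carbon bearing ring D while charge builds beside ring C, the side-on approach open to cis-alkenes places both alkene aryl groups syn to the carbene aryl group, and the chiral carboxylate pocket selects the alkene face, which fixes C2 (S) together with C1 and C3.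

**Step 11**
Reactants: 15 (1S,2S,3R)-1,2,3-triarylcyclopropyl vanillyl ketone (hepta-isopropyl ether)
Product: 17 [(1S,2R,3S)-2-(3,5-diisopropoxyphenyl)-3-(2,4-diisopropoxyphenyl)-4,6-diisopropoxy-2,3-dihydro-1H-inden-1-yl](4-isopropoxy-3-methoxyphenyl)methanone, via ring-opened zwitterion 16 (not isolated)
Conditions: Sc(OTf)3 (10 mol %), CH2Cl2, −20 °C → rt
Reagents that add atoms: none
Why: Proposed new method: Sc(OTf)3 binds the ketone oxygen of 15 and the crowded C1–C3 bond heterolyses to zwitterion 16 (scandium enolate at C1, quinone-methide-like 2,4-diisopropoxybenzyl cation at C3); after rotation about C1–C2 and C2–C3 the ortho carbon of the C1 aryl group (the future C3a, ortho to one isopropoxy group and para to the other) attacks C3 and rearomatisation passes its proton to the enolate carbon, so the net change is a catalytic isomerisation. The closest known reaction types are the Lewis-acid cyclisation of aryl 2-arylcyclopropyl ketones to 4-aryl-1-tetralones and the Friedel–Crafts ring opening of donor–acceptor cyclopropanes by electron-rich arenes, whereas capture by an aryl group that sits on the acceptor carbon itself, turning a cyclopropane into an indane, is not established. The single ring closed is ring B, by a five-membered Friedel–Crafts cycloalkylation that is 5-exo-trig at the C3=C(aryl) bond of the quinone-methide form, with bond C7a–C3a of ring A endocyclic. C3 is planar in 16 and is rebuilt under control of the untouched C2 stereocentre, ring C taking the face away from ring D (2,3-trans, which reversible closure should also favour), while C1 is protonated or equilibrated through the enol to the 1,2-trans ketone and its configuration is of no consequence. Three selectivities are needed: C1–C3 over C1–C2 cleavage, secured because only C3 carries an ortho/para-dioxygenated aryl group whereas ring D has its oxygens meta; carbon over oxygen capture, secured because Cloke–Wilson closure on the enolate oxygen re-ionises under the catalyst whereas C–C closure with rearomatisation is the sink; and ring A over ring E (the tetralone mode), secured because ring E is conjugated with the acceptor and has no doubly activated position. Loss of the C2 proton from 16 would erode enantiopurity, so base is excluded and the temperature is kept low.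

**Step 12**
Reactants: 17 (1S,2R,3S)-1-aroyl-2,3-diarylindane
Product: 18 [(1S,2R,3S)-2-(3,5-diisopropoxyphenyl)-3-(2,4-diisopropoxyphenyl)-4,6-diisopropoxy-2,3-dihydro-1H-inden-1-yl](4-isopropoxy-3-methoxyphenyl)methanol (carbinol epimers)
Conditions: NaBH4, THF–MeOH, 0 °C → rt
Reagents that add atoms: none
Why: Borohydride reduction of the aryl ketone, whose new carbinol centre may form as a mixture of epimers without harm because it and C1 both become sp2 in the next step.

**Step 13**
Reactants: 18 indanyl(aryl)methanol
Product: 19 (1E,2S,3S)-2-(3,5-diisopropoxyphenyl)-3-(2,4-diisopropoxyphenyl)-4,6-diisopropoxy-1-(4-isopropoxy-3-methoxybenzylidene)indane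
Conditions: p-TsOH·H2O (10 mol %), CH2Cl2, 0 °C → rt
Reagents that add atoms: none
Why: Acid-catalysed E1 dehydration, in which the 4-isopropoxy-3-methoxybenzylic cation forms readily and sheds the C1 hydrogen to give the alkene conjugated with rings A and E, the E isomer being favoured kinetically and by reversible protonation because the Z isomer presses ring E against C7–H, while the trans-disposed ring D cannot reach the cation and C2 and C3 are not touched.

**Step 14**
Reactants: 19 hepta-O-isopropyl ether of the target
Product: 20 (1E,2S,3S)-2-(3,5-dihydroxyphenyl)-3-(2,4-dihydroxyphenyl)-1-(4-hydroxy-3-methoxybenzylidene)-2,3-dihydro-1H-indene-4,6-diol (target)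
Conditions: BCl3 (12 equiv), CH2Cl2, −78 → 0 °C; then H2O
Reagents that add atoms: none
Why: Boron trichloride ether cleavage, in which coordination to oxygen followed by loss of the secondary isopropyl group to chloride is much faster than displacement at methyl, so the seven isopropyl ethers should fall while the aryl methyl ether, the alkene and both stereocentres stay.

**Compound list**
1 | 3,5-dihydroxyphenylacetic acid | OC(=O)Cc1cc(O)cc(O)c1 | starting material
2 | isopropyl (3,5-diisopropoxyphenyl)acetate | CC(C)OC(=O)Cc1cc(OC(C)C)cc(OC(C)C)c1 | intermediate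
3 | (3,5-diisopropoxyphenyl)acetic acid | OC(=O)Cc1cc(OC(C)C)cc(OC(C)C)c1 | intermediate
4 | 1-[(3,5-diisopropoxyphenyl)acetyl]imidazole (not isolated) | O=C(Cc1cc(OC(C)C)cc(OC(C)C)c1)n1ccnc1 | intermediate
5 | 2-(3,5-diisopropoxyphenyl)-N-methoxy-N-methylacetamide | CON(C)C(=O)Cc1cc(OC(C)C)cc(OC(C)C)c1 | intermediate
6 | 4-bromo-2-methoxyphenol | COc1cc(Br)ccc1O | starting material
7 | 4-bromo-1-isopropoxy-2-methoxybenzene | COc1cc(Br)ccc1OC(C)C | intermediate
8 | (4-isopropoxy-3-methoxyphenyl)magnesium bromide (not isolated) | COc1cc([Mg]Br)ccc1OC(C)C | intermediate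
9 | 2-(3,5-diisopropoxyphenyl)-1-(4-isopropoxy-3-methoxyphenyl)ethanone | COc1cc(C(=O)Cc2cc(OC(C)C)cc(OC(C)C)c2)ccc1OC(C)C | intermediate
10 | 2-diazo-2-(3,5-diisopropoxyphenyl)-1-(4-isopropoxy-3-methoxyphenyl)ethanone | COc1cc(C(=O)C(=[N+]=[N-])c2cc(OC(C)C)cc(OC(C)C)c2)ccc1OC(C)C | intermediate
11 | 2,4-dihydroxybenzaldehyde | O=Cc1ccc(O)cc1O | starting material
12 | 2,4-diisopropoxybenzaldehyde | CC(C)Oc1ccc(C=O)c(OC(C)C)c1 | intermediate
13 | (E)-2-(3,5-diisopropoxyphenyl)-3-(2,4-diisopropoxyphenyl)prop-2-enoic acid | OC(=O)/C(c1cc(OC(C)C)cc(OC(C)C)c1)=C/c1ccc(OC(C)C)cc1OC(C)C | intermediate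
14 | (Z)-2,3',4,5'-tetraisopropoxystilbene | CC(C)Oc1cc(/C=C\c2ccc(OC(C)C)cc2OC(C)C)cc(OC(C)C)c1 | intermediate
15 | (1S,2S,3R)-1,2,3-triarylcyclopropyl vanillyl ketone, all aryl groups cis, hepta-isopropyl ether | COc1cc(C(=O)[C@@]2(c3cc(OC(C)C)cc(OC(C)C)c3)[C@H](c3cc(OC(C)C)cc(OC(C)C)c3)[C@@H]2c2ccc(OC(C)C)cc2OC(C)C)ccc1OC(C)C | intermediate
16 | ring-opened zwitterion: enolate at C1 (scandium-bound, metal not drawn), benzylic cation at C3, C2 unchanged (not isolated) | COc1cc(C([O-])=C(c2cc(OC(C)C)cc(OC(C)C)c2)[C@@H]([CH+]c2ccc(OC(C)C)cc2OC(C)C)c2cc(OC(C)C)cc(OC(C)C)c2)ccc1OC(C)C | intermediate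
17 | (1S,2R,3S)-1-aroyl-2,3-diarylindane, 1,2-trans and 2,3-trans, hepta-isopropyl ether | COc1cc(C(=O)[C@@H]2c3cc(OC(C)C)cc(OC(C)C)c3[C@H](c3ccc(OC(C)C)cc3OC(C)C)[C@H]2c2cc(OC(C)C)cc(OC(C)C)c2)ccc1OC(C)C | intermediate
18 | (1S,2R,3S)-indanyl(aryl)methanol, carbinol carbon as epimer mixture | COc1cc(C(O)[C@@H]2c3cc(OC(C)C)cc(OC(C)C)c3[C@H](c3ccc(OC(C)C)cc3OC(C)C)[C@H]2c2cc(OC(C)C)cc(OC(C)C)c2)ccc1OC(C)C | intermediate
19 | (1E,2S,3S)-1-benzylidene-2,3-diarylindane, hepta-isopropyl ether | COc1cc(/C=C2/c3cc(OC(C)C)cc(OC(C)C)c3[C@H](c3ccc(OC(C)C)cc3OC(C)C)[C@H]2c2cc(OC(C)C)cc(OC(C)C)c2)ccc1OC(C)C | intermediate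
20 | CNP0122890.1, (1E,2S,3S)-2-(3,5-dihydroxyphenyl)-3-(2,4-dihydroxyphenyl)-1-(4-hydroxy-3-methoxybenzylidene)-2,3-dihydro-1H-indene-4,6-diol | COc1cc(/C=C2/c3cc(O)cc(O)c3[C@H](c3ccc(O)cc3O)[C@H]2c2cc(O)cc(O)c2)ccc1O | target

**Total step count:** 14
**Longest linear sequence:** 10 steps (1, 2, 3, 5, 6, 10, 11, 12, 13, 14)

**Steps most likely to fail**

1. **Step 11 (labelled step).** The open ion pair may collapse on the enolate oxygen, lose the C2 proton (erosion of enantiopurity) or close onto ring E faster than ring A closes the five-membered ring.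
   - The fallback sets out from 15 and comes back at 17. It separates ring opening and arylation into two known reactions.
   - Lewis-acid-catalysed methanolysis of the donor–acceptor cyclopropane (Yb(OTf)3 cat., MeOH–CH2Cl2, 0 °C) should give the (3R)-γ-methoxy ketone F1, with C2 untouched and the two flanking centres as mixtures.
   - C1 is now tetrahedral and the enolate is gone. Ionisation of the benzylic ether (BF3·OEt2, CH2Cl2, −40 °C) is then an ordinary intramolecular Friedel–Crafts cycloalkylation of a 1,3-diarylpropyl cation to a 1-arylindane, which gives 17.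

2. **Step 10.** Carbene transfer to the crowded Z-alkene may be slow. Wolff rearrangement of the keto carbene, insertion into isopropyl methine C–H bonds or attack on the electron-rich rings could then take over, or facial discrimination may be weak.
   - The fallback sets out from 9 and 12 and comes back at 17. It replaces carbene chemistry by a sulfur-ylide Michael-initiated ring closure (Corey–Chaykovsky type) in which C2 is the ylide carbon.
   - Knoevenagel condensation of 9 with 12 (piperidine, AcOH, toluene, Dean–Stark) should give the α-aryl chalcone F2.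
   - Commercial 3,5-dihydroxybenzyl alcohol F3 is alkylated (2-bromopropane, K2CO3, DMF) to (3,5-diisopropoxyphenyl)methanol F4. This is converted with PBr3 into 3,5-diisopropoxybenzyl bromide F5.
   - F5 is alkylated onto (2S,5S)-2,5-dimethylthiolane with AgBF4 to give the sulfonium tetrafluoroborate F6. The antipode of this C2-symmetric sulfide is chosen by analogy with its benzylidene transfer to aldehydes.
   - Deprotonation (LiHMDS, THF, −78 °C) and addition of F2 should give the (2S)-cyclopropyl ketone F7. The ylide face fixes C2.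
   - The configurations at C1 and C3 do not matter, because the conditions of step 11 erase both and lead F7 to 17.

3. **Step 14.** Sevenfold dealkylation of the acid-sensitive benzylidene indane may be accompanied by re-alkylation of the resorcinol rings, migration of the exocyclic double bond into ring B (loss of C2) or chelation-assisted loss of the methyl ether.
   - The fallback sets out from 17 and comes back at 20. It moves the harsh step ahead of alkene formation and changes to fluoride-labile groups.
   - BCl3 on the robust ketone 17 should give the heptaphenol ketone F8.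
   - TBSCl and imidazole in DMF give the hepta-TBS ketone F9.
   - NaBH4 in THF–EtOH gives the hepta-TBS carbinol F10.
   - Catalytic p-TsOH in CH2Cl2 gives the hepta-TBS benzylidene indane F11.
   - Bu4NF buffered with AcOH in THF at 0 °C releases 20 under nearly neutral conditions.

**Further compounds**
F1 | step 11 | (3R)-2,3-bis(3,5-diisopropoxyphenyl)-4-(2,4-diisopropoxyphenyl)-1-(4-isopropoxy-3-methoxyphenyl)-4-methoxybutan-1-one (C2 and C4 of the butanone as mixtures) | COc1cc(C(=O)C(c2cc(OC(C)C)cc(OC(C)C)c2)[C@@H](C(OC)c2ccc(OC(C)C)cc2OC(C)C)c2cc(OC(C)C)cc(OC(C)C)c2)ccc1OC(C)C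
F2 | step 10 | (E)-2-(3,5-diisopropoxyphenyl)-3-(2,4-diisopropoxyphenyl)-1-(4-isopropoxy-3-methoxyphenyl)prop-2-en-1-one | COc1cc(C(=O)/C(c2cc(OC(C)C)cc(OC(C)C)c2)=C/c2ccc(OC(C)C)cc2OC(C)C)ccc1OC(C)C
F3 | step 10 | 3,5-dihydroxybenzyl alcohol (commercial) | OCc1cc(O)cc(O)c1
F4 | step 10 | (3,5-diisopropoxyphenyl)methanol | OCc1cc(OC(C)C)cc(OC(C)C)c1
F5 | step 10 | 3,5-diisopropoxybenzyl bromide | BrCc1cc(OC(C)C)cc(OC(C)C)c1
F6 | step 10 | (2S,5S)-1-(3,5-diisopropoxybenzyl)-2,5-dimethylthiolanium tetrafluoroborate | C[C@H]1CC[C@H](C)[S+]1Cc1cc(OC(C)C)cc(OC(C)C)c1.F[B-](F)(F)F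
F7 | step 10 | (2S,3S)-1,2,3-triarylcyclopropyl vanillyl ketone, rings C and D trans, C1 as epimer mixture | COc1cc(C(=O)C2(c3cc(OC(C)C)cc(OC(C)C)c3)[C@H](c3cc(OC(C)C)cc(OC(C)C)c3)[C@H]2c2ccc(OC(C)C)cc2OC(C)C)ccc1OC(C)C
F8 | step 14 | (1S,2R,3S)-1-aroyl-2,3-diarylindane heptaphenol | COc1cc(C(=O)[C@@H]2c3cc(O)cc(O)c3[C@H](c3ccc(O)cc3O)[C@H]2c2cc(O)cc(O)c2)ccc1O
F9 | step 14 | hepta-O-TBS ether of F8 | COc1cc(C(=O)[C@@H]2c3cc(O[Si](C)(C)C(C)(C)C)cc(O[Si](C)(C)C(C)(C)C)c3[C@H](c3ccc(O[Si](C)(C)C(C)(C)C)cc3O[Si](C)(C)C(C)(C)C)[C@H]2c2cc(O[Si](C)(C)C(C)(C)C)cc(O[Si](C)(C)C(C)(C)C)c2)ccc1O[Si](C)(C)C(C)(C)C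
F10 | step 14 | hepta-O-TBS indanyl(aryl)methanol, carbinol epimers | COc1cc(C(O)[C@@H]2c3cc(O[Si](C)(C)C(C)(C)C)cc(O[Si](C)(C)C(C)(C)C)c3[C@H](c3ccc(O[Si](C)(C)C(C)(C)C)cc3O[Si](C)(C)C(C)(C)C)[C@H]2c2cc(O[Si](C)(C)C(C)(C)C)cc(O[Si](C)(C)C(C)(C)C)c2)ccc1O[Si](C)(C)C(C)(C)C
F11 | step 14 | (1E,2S,3S)-hepta-O-TBS ether of the target | COc1cc(/C=C2/c3cc(O[Si](C)(C)C(C)(C)C)cc(O[Si](C)(C)C(C)(C)C)c3[C@H](c3ccc(O[Si](C)(C)C(C)(C)C)cc3O[Si](C)(C)C(C)(C)C)[C@H]2c2cc(O[Si](C)(C)C(C)(C)C)cc(O[Si](C)(C)C(C)(C)C)c2)ccc1O[Si](C)(C)C(C)(C)C
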